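Take the green flask apart and build it up again, one process at a time.

| flask | starting material | reagent | catalyst | product | time |
|---|---|---|---|---|---|
| blue | 150 mM | 375 mM | 12.0 mM |  |  |
| violet | 75.0 mM | 300 mM | 12.0 mM |  |  |
| grey | 150 mM | 375 mM | 12.0 mM | 45.0 mM |  |
| green | 150 mM | 120 mM | 6.00 mM |  | 180 s |

- blue run (time / s: [product] / mM): 26: 8.4; 51: 22.2; 77: 30.8; 100: 37.1; 130: 38.0; 150: 40.1; 180: 42.4
- violet run (time / s: [product] / mM): 26: 4.3; 51: 10.7; 77: 15.4; 100: 17.6; 130: 19.2; 150: 18.5; 180: 21.8
- grey run (time / s: [product] / mM): 26: 55.4; 51: 66.3; 77: 74.4; 100: 80.1; 130: 84.0; 150: 84.8; 180: 85.4

(standard deviation of a reading: 1 mM)

* product in the green run at 180 s, as a share of the starting material charged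

- Overall: starting material + reagent -> product, with catalyst as catalyst.
- Constant volume, constant temperature.
- The analysis sees a species whether free or bound.
- "The second partner" is reagent.

Start with the main step alone. In the green flask reagent is the limiting reagent, and it caps product at 80.0% of the starting material charged. Between its readings at 26 s and 77 s the blue run makes product at 0.439 mM s⁻¹. Give the green flask half of that rate for its halved catalyst charge, hold it for 180 s, and you get 39.5 mM, or 26.4%. That is the early end of the reckoning.

Now add the stall. The blue run reads 37.1 mM at 100 s but gains just 5.30 mM more by 180 s, with c(reagent) still near 333 mM. The grey run, charged with 45.0 mM of product, has made 40.4 mM of new product at 180 s, about what the blue run has made, so I do not read product as the brake. The violet run, with half the starting material, ends at about half the blue product, so the stall sits at a share of the charge. Read it as a contest and score it with the catch ratio, the product made by the asked time over the starting material charged minus that product: 0.394 for the blue run at 180 s. The violet run gives 0.410, and the grey run, counting new product, gives 0.369. My assumption, untested by these runs, is that the ratio scales with catalyst charged. That makes it 0.197 for the green flask, a share of 16.5%, lower than the main step's figure.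

Then the rest. That much product takes c(reagent) from 120 mM to about 95.3 mM, so the cap stays distant. Going from the blue to the violet charge, which lowers reagent from 375 mM to 300 mM along with the starting material, moves the catch ratio no further than the scatter, and that gives no size for 120 mM. I keep my figure and expect the flask somewhat lower.

The forecast says 14%, lower than my figure, and holds that “added product neither inhibits the reaction nor sets an equilibrium”. The green flask gives 13.2%.

    active catalyst + starting material → catalyst-substrate complex (0.7010 L mol⁻¹ s⁻¹)
    catalyst-substrate complex + reagent → product + active catalyst (0.8870 L mol⁻¹ s⁻¹)
    starting material → decomposed substrate (0.01500 s⁻¹)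
    catalyst → active catalyst (0.07500 s⁻¹)

That is a catch ratio of 0.152, lower than my 0.197. The contest is now visible: the rival of the main step is the conversion of starting material into decomposed substrate. Run the green flask without that conversion and it reaches 28.1% instead of 13.2%, close to the 26.4% of the main step alone. The catch ratio of that second flask climbs to 0.391.

(Readings and results are simulated with made-up constants; noise was put on by code.)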